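## Retrosynthetic overview
1. The target's tetrahydrofuran (THF) comes from a γ-aryl-γ-butyrolactone, which is built early and carried through. Late in the route its C=O is taken to CH2 by DIBAL, then Et3SiH/BF3.
2. The tertiary carbinol (C8′) comes from Davis hydroxylation of the enolate of an α-benzyl lactone, delivered anti to the β-CH2OTBDPS group. The benzyl group comes from enolate alkylation.
3. The β-CH2OH stereocentre (C8) comes from trans-selective vinyl-cuprate addition to a 5-aryl butenolide, then vinyl → CHO → CH2OH, with the last reduction done by a ketoreductase.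
4. The benzylic stereocentre (C7) is set first by Ru-TsDPEN asymmetric transfer hydrogenation of an aroylpropionate, which comes from a Stetter reaction of benzyl-vanillin with ethyl acrylate.

Assumptions: both phenols are carried as benzyl ethers. Ar = 4-(benzyloxy)-3-methoxyphenyl. The (R,R)-TsDPEN-Ru catalyst gives the (R)-carbinol, by analogy with acetophenone.

## Route

**Step 1**
Reactants: 1 (4-(benzyloxy)-3-methoxybenzaldehyde), 2 (ethyl acrylate)
Product: 3 (ethyl 4-[4-(benzyloxy)-3-methoxyphenyl]-4-oxobutanoate)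
Conditions: 3-benzyl-5-(2-hydroxyethyl)-4-methylthiazolium chloride (20 mol%), Et3N, EtOH, 80 °C
Reagents that add atoms: none (the thiazolium is a catalyst)
Why: Stetter reaction. An NHC-derived Breslow intermediate adds the aldehyde C–H across the acrylate to give the 1,4-ketoester. No stereocentre is formed.

**Step 2**
Reactants: 3
Product: 4 (ethyl (4R)-4-[4-(benzyloxy)-3-methoxyphenyl]-4-hydroxybutanoate)
Conditions: RuCl[(R,R)-TsDPEN](p-cymene) (1 mol%), HCO2H/Et3N (5:2), EtOAc, 30 °C
Reagents that add atoms: none (formal H2 from formate)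
Why: Noyori–Ikariya asymmetric transfer hydrogenation. The chiral Ru–H reduces the aryl ketone enantioselectively, setting C7 as the first stereocentre (R). The ester, benzyl ether and aryl ether are untouched.

**Step 3**
Reactants: 4
Product: 5 ((5R)-5-Ar-dihydrofuran-2(3H)-one)
Conditions: LiOH, THF/H2O, rt; then 1 M HCl to pH 2, rt
Reagents that add atoms: none
Why: Saponification followed by mild acidification closes the 5-membered lactone (γ-hydroxy acid lactonisation). The mild, non-heating conditions avoid ionising the electron-rich benzylic C–O, so C7 is retained.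

**Step 4**
Reactants: 5, 6 (phenylselenenyl chloride)
Product: 7 ((5R)-5-Ar-3-(phenylselanyl)dihydrofuran-2(3H)-one, epimeric at C3)
Conditions: LDA (1.1 equiv), THF, −78 °C; then 6, −78 → 0 °C
Reagents that add atoms: PhSeCl, Cl[Se]c1ccccc1 (adds PhSe)
Why: The lactone enolate is selenylated at the α-carbon. The C3 epimers are irrelevant because C3 becomes sp2 in Step 5.

**Step 5**
Reactants: 7
Product: 8 ((5R)-5-Ar-furan-2(5H)-one)
Conditions: 30% H2O2, CH2Cl2, 0 °C → rt
Reagents that add atoms: none (PhSeOH is lost)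
Why: Selenoxide syn-elimination gives the conjugated butenolide. No amine base is used, to avoid γ-deprotonation and racemisation at the benzylic γ-carbon.

**Step 6**
Reactants: 8, 9 (vinylmagnesium bromide)
Product: 10 ((4S,5R)-5-Ar-4-vinyldihydrofuran-2(3H)-one)
Conditions: CuBr·SMe2 (20 mol%), TMSCl, THF, −78 → −40 °C
Reagents that add atoms: vinylmagnesium bromide, C=C[Mg]Br (adds vinyl)
Why: Cu-catalysed 1,4-addition, with TMSCl trapping the enolate. The vinyl group adds to the face anti to the γ-aryl group, so C8 is set trans to C7.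

**Step 7**
Reactants: 10
Product: 11 ((2R,3R)-2-Ar-5-oxotetrahydrofuran-3-carbaldehyde)
Conditions: OsO4 (5 mol%), NaIO4 (4 equiv), 2,6-lutidine, dioxane/H2O 3:1, rt
Reagents that add atoms: NaIO4, [Na+].[O-]I(=O)(=O)=O (supplies the aldehyde O)
Why: Lemieux–Johnson oxidative cleavage of the terminal alkene. The aldehyde α-carbon (C8) is the thermodynamically preferred trans isomer, so any epimerisation favours the desired configuration.

**Step 8 (enzymatic step)**
Reactants: 11
Product: 12 ((4S,5R)-5-Ar-4-(hydroxymethyl)dihydrofuran-2(3H)-one)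
Conditions: ketoreductase (KRED, NADPH-dependent alcohol dehydrogenase, oxidoreductase class), NADP+ (cat.), D-glucose, glucose dehydrogenase (cofactor recycling), KPi pH 7.0, 10% DMSO, 30 °C
Reagents that add atoms: none (net H2 from glucose via NADPH)
Why: Enzymatic aldehyde reduction at neutral pH is chemoselective for the CHO over the lactone. It avoids the base-mediated β-elimination (retro-oxa-Michael) and C8 epimerisation that hydride reagents risk in this β-acyloxy aldehyde.

**Step 9**
Reactants: 12, 13 (TBDPSCl)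
Product: 14 ((4S,5R)-4-(TBDPSO-methyl)-5-Ar-dihydrofuran-2(3H)-one)
Conditions: imidazole, DMF, 0 °C → rt
Reagents that add atoms: TBDPSCl, CC(C)(C)[Si](Cl)(c1ccccc1)c1ccccc1 (adds TBDPS)
Why: Silylation of the primary alcohol. The bulky silyl group blocks one face for Step 11 and prevents translactonisation.

**Step 10**
Reactants: 14, 15 (4-(benzyloxy)-3-methoxybenzyl chloride)
Product: 16 ((3R,4S,5R)-3-(4-benzyloxy-3-methoxybenzyl)-4-(TBDPSO-methyl)-5-Ar-dihydrofuran-2(3H)-one, trans major, as a C3 epimer mixture)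
Conditions: LiHMDS (1.1 equiv), THF, −78 °C; then 15, NaI (cat.), DMPU, −78 → −20 °C
Reagents that add atoms: 15, COc1cc(CCl)ccc1OCc1ccccc1 (adds the benzyl group)
Why: Lactone enolate C-alkylation. The C3 configuration is erased by re-enolisation in Step 11, so it does not matter.

**Step 11**
Reactants: 16, 17 (Davis 2-(phenylsulfonyl)-3-phenyloxaziridine)
Product: 18 ((3R,4S,5R)-3-hydroxy-3-benzyl-4-(TBDPSO-methyl)-5-Ar-lactone)
Conditions: LiHMDS (1.3 equiv), THF, −78 °C; then 17, −78 °C, 1 h
Reagents that add atoms: 17, O=S(=O)(c1ccccc1)N1OC1c1ccccc1 (adds O)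
Why: Enolate hydroxylation with an oxaziridine. The planar tetrasubstituted enolate is oxidised on the face anti to the adjacent CH2OTBDPS group. The OH therefore ends up trans to CH2OTBDPS and cis to the aryl group, and the benzyl group is pushed cis to CH2OTBDPS, as in the target. This sets C8′.

**Step 12**
Reactants: 18
Product: 19 (lactol, (3R,4S,5R)-3-benzyl-4-(TBDPSO-methyl)-5-Ar-tetrahydrofuran-2,3-diol, anomeric mixture)
Conditions: DIBAL-H (2.5 equiv), CH2Cl2, −78 °C
Reagents that add atoms: none (hydride only)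
Why: Partial reduction of the lactone to the lactol. No stereocentre is touched; the new anomeric centre is removed in Step 13.

**Step 13**
Reactants: 19
Product: 20 ((2R,3S,4R)-4-(4-benzyloxy-3-methoxybenzyl)-2-Ar-3-(TBDPSO-methyl)tetrahydrofuran-4-ol)
Conditions: Et3SiH (6 equiv), BF3·OEt2 (3 equiv), CH2Cl2, −78 → −30 °C
Reagents that add atoms: none (hydride only)
Why: Ionic deoxygenation. The lactol gives a cyclic oxocarbenium ion, which Et3SiH reduces to the THF CH2. The low temperature prevents ionisation at C7, so C7 is kept.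

**Step 14**
Reactants: 20
Product: 21 ((2R,3S,4R)-4-(4-benzyloxy-3-methoxybenzyl)-2-Ar-3-(hydroxymethyl)tetrahydrofuran-4-ol)
Conditions: TBAF (2 equiv), THF, 0 °C → rt
Reagents that add atoms: none
Why: Fluoride cleaves the Si–O bond of the TBDPS ether. The benzyl ethers and the tertiary alcohol are unaffected.

**Step 15**
Reactants: 21
Product: 22 (target, (2R,3S,4R)-2-(4-hydroxy-3-methoxyphenyl)-4-(4-hydroxy-3-methoxybenzyl)-3-(hydroxymethyl)tetrahydrofuran-4-ol)
Conditions: H2 (1 atm), 10% Pd/C, EtOAc/MeOH 1:1, rt, 1–2 h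
Reagents that add atoms: none (H2)
Why: Hydrogenolysis removes both aryl O-benzyl groups. The short reaction time at 1 atm leaves the benzylic C7–O bond of the THF intact.

## Compound list
(Ar = 4-(benzyloxy)-3-methoxyphenyl)

| No. | Name | SMILES | Role |
|---|---|---|---|
| 1 | 4-(benzyloxy)-3-methoxybenzaldehyde | COc1cc(C=O)ccc1OCc1ccccc1 | starting material |
| 2 | ethyl acrylate | C=CC(=O)OCC | starting material |
| 3 | ethyl 4-Ar-4-oxobutanoate | CCOC(=O)CCC(=O)c1ccc(OCc2ccccc2)c(OC)c1 | intermediate |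
| 4 | ethyl (4R)-4-Ar-4-hydroxybutanoate | CCOC(=O)CC[C@@H](O)c1ccc(OCc2ccccc2)c(OC)c1 | intermediate |
| 5 | (5R)-5-Ar-dihydrofuran-2(3H)-one | O=C1CC[C@H](c2ccc(OCc3ccccc3)c(OC)c2)O1 | intermediate |
| 6 | phenylselenenyl chloride | Cl[Se]c1ccccc1 | starting material |
| 7 | (5R)-5-Ar-3-(phenylselanyl)dihydrofuran-2(3H)-one (C3 epimers) | O=C1C([Se]c2ccccc2)C[C@H](c2ccc(OCc3ccccc3)c(OC)c2)O1 | intermediate |
| 8 | (5R)-5-Ar-furan-2(5H)-one | O=C1C=C[C@H](c2ccc(OCc3ccccc3)c(OC)c2)O1 | intermediate |
| 9 | vinylmagnesium bromide | C=C[Mg]Br | starting material |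
| 10 | (4S,5R)-5-Ar-4-vinyldihydrofuran-2(3H)-one | O=C1C[C@@H](C=C)[C@H](c2ccc(OCc3ccccc3)c(OC)c2)O1 | intermediate |
| 11 | (2R,3R)-2-Ar-5-oxotetrahydrofuran-3-carbaldehyde | O=C1C[C@@H](C=O)[C@H](c2ccc(OCc3ccccc3)c(OC)c2)O1 | intermediate |
| 12 | (4S,5R)-5-Ar-4-(hydroxymethyl)dihydrofuran-2(3H)-one | O=C1C[C@@H](CO)[C@H](c2ccc(OCc3ccccc3)c(OC)c2)O1 | intermediate |
| 13 | tert-butyldiphenylsilyl chloride | CC(C)(C)[Si](Cl)(c1ccccc1)c1ccccc1 | starting material |
| 14 | TBDPS ether of 12 | O=C1C[C@@H](CO[Si](c2ccccc2)(c2ccccc2)C(C)(C)C)[C@H](c2ccc(OCc3ccccc3)c(OC)c2)O1 | intermediate |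
| 15 | 4-(benzyloxy)-3-methoxybenzyl chloride | COc1cc(CCl)ccc1OCc1ccccc1 | starting material |
| 16 | (3R,4S,5R)-3-benzyl-type α-benzyl lactone (trans major) | O=C1[C@H](Cc2ccc(OCc3ccccc3)c(OC)c2)[C@@H](CO[Si](c2ccccc2)(c2ccccc2)C(C)(C)C)[C@H](c2ccc(OCc3ccccc3)c(OC)c2)O1 | intermediate |
| 17 | Davis 2-(phenylsulfonyl)-3-phenyloxaziridine | O=S(=O)(c1ccccc1)N1OC1c1ccccc1 | starting material |
| 18 | α-hydroxy-α-benzyl lactone | O=C1[C@@](O)(Cc2ccc(OCc3ccccc3)c(OC)c2)[C@@H](CO[Si](c2ccccc2)(c2ccccc2)C(C)(C)C)[C@H](c2ccc(OCc3ccccc3)c(OC)c2)O1 | intermediate |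
| 19 | lactol (anomeric mixture) | OC1[C@@](O)(Cc2ccc(OCc3ccccc3)c(OC)c2)[C@@H](CO[Si](c2ccccc2)(c2ccccc2)C(C)(C)C)[C@H](c2ccc(OCc3ccccc3)c(OC)c2)O1 | intermediate |
| 20 | TBDPS-protected THF | C1[C@@](O)(Cc2ccc(OCc3ccccc3)c(OC)c2)[C@@H](CO[Si](c2ccccc2)(c2ccccc2)C(C)(C)C)[C@H](c2ccc(OCc3ccccc3)c(OC)c2)O1 | intermediate |
| 21 | bis-benzyl THF alcohol | C1[C@@](O)(Cc2ccc(OCc3ccccc3)c(OC)c2)[C@@H](CO)[C@H](c2ccc(OCc3ccccc3)c(OC)c2)O1 | intermediate |
| 22 | target (CID44566587) | COc1cc(C[C@]2(O)CO[C@@H](c3ccc(O)c(OC)c3)[C@@H]2CO)ccc1O | target |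

## Totals
- Total steps: 15.
- Longest linear sequence: 15 steps (Step 1 → Step 15).

## Three steps most likely to fail
1. **Step 11 (facial selectivity of α-hydroxylation).** The 1,3-cis γ-aryl group may erode the anti-to-CH2OTBDPS preference.
   Fallback (different approach): install C8′ first by Sharpless asymmetric epoxidation of 2-(arylmethyl)prop-2-en-1-ol and cyanide opening to a 4-benzyl-4-hydroxybutyrolactone. Then aldol with the aryl aldehyde, reduce the lactone to the tetraol, and close the THF by acid-catalysed benzylic cyclodehydration.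
2. **Step 13 (lactol ionic deoxygenation).** Benzylic C7–O ionisation or dehydration of the tertiary alcohol could compete.
   Fallback: reduce 18 with LiAlH4 to the triol and close the THF by acid-catalysed SN1 cyclodehydration, where the C7 aryl group settles trans to the CH2OH by thermodynamic control.
3. **Step 5 (butenolide formation, risk of racemisation).** The acidic benzylic γ-H could lose ee.
   Fallback: skip the butenolide. Use Ru-catalysed transfer hydrogenation with dynamic kinetic resolution of diethyl 2-aroylsuccinate, lactonise, epimerise to the trans lactone, and hydrolyse the exocyclic ester with pig liver esterase. Then reduce the resulting acid with BH3 to give 12.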